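**Plan**

- Labels: ring C1 (isopropenyl), C2=C3(CH3), C4 (C7H2–OAr), C5 (CH3 and chain C10–C11–C12O2H), C6H2.
- Enabling feature: with C7 at the carboxyl level and C10=C11 as a vinyl group, the cis pair on C4/C5 is what an ester-enolate [3,3] shift leaves when an allylic ester joins C7 to C11 through oxygen. That ester is a ten-membered lactone ring (O, C7, C4, C3, C2, C1, C6, C5, C10, C11), which contracts to the cyclohexene ring.
- Cuts, in retrosynthetic order: C11–C12 (hydroformylation, oxidation), aryl O–C7 (Mitsunobu), ring bond C4–C5 (transannular Ireland–Claisen), lactone O–C11 (Mitsunobu lactonisation), C3–C4 (zinc enolate coupling), C2=C3 (α-iodo-Wittig), C1–C6 (auxiliary alkylation).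
- Forward: a (Z)-C5 allylic bromide is joined to a senecioyl imide and the chain is extended to the (Z,Z)-hydroxy acid. The ten-membered lactone is the first ring, the cyclohexene arises from it in the key step, the coumarin is attached next and C12 is added last.
- Stereochemistry: C1 from the oxazolidinone alkylation; both Z alkenes from Still–Gennari and α-iodo-Wittig olefinations; C4 and C5 from the cis-fused [3,3] array, their sense relative to C1 from the pseudoequatorial isopropenyl group.

Key step: step 12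

Remark: the ketene acetal of the key step is written with the ring oxygen and C3 cis about the ketene acetal double bond; the opposite geometry would lead to the same C4/C5 relationship.

**Route**

Step 1
Reactants: 1 2-(tert-butyldimethylsilyloxy)acetaldehyde; 2 ethyl 2-[bis(2,2,2-trifluoroethoxy)phosphoryl]propanoate
Product: 3 ethyl (2Z)-4-(tert-butyldimethylsilyloxy)-2-methylbut-2-enoate
Conditions: KN(SiMe3)2, 18-crown-6, THF, −78 °C
Reagents that add atoms: none
Why: Still–Gennari olefination, in which the electron-poor phosphonate anion adds irreversibly under dissociating conditions and the fast-eliminating adduct gives the (Z)-enoate, fixing the geometry of the alkene that becomes C5=C10.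

Step 2
Reactants: 3 ethyl (2Z)-4-(tert-butyldimethylsilyloxy)-2-methylbut-2-enoate
Product: 4 (2Z)-4-(tert-butyldimethylsilyloxy)-2-methylbut-2-en-1-ol
Conditions: i-Bu2AlH, CH2Cl2, −78 °C
Reagents that add atoms: none
Why: 1,2-reduction of the enoate by the aluminium hydride at low temperature should give the allylic alcohol with alkene geometry and silyl ether intact.

Step 3
Reactants: 4 (2Z)-4-(tert-butyldimethylsilyloxy)-2-methylbut-2-en-1-ol
Product: 5 (2Z)-1-bromo-4-(tert-butyldimethylsilyloxy)-2-methylbut-2-ene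
Conditions: CBr4, PPh3, CH2Cl2, 0 °C
Reagents that add atoms: tetrabromomethane, BrC(Br)(Br)Br
Why: Appel bromination, an SN2 displacement of the alkoxyphosphonium ion at the primary allylic carbon, should proceed without allylic transposition or loss of Z geometry.

Step 4
Reactants: 6 (4R)-4-benzyl-1,3-oxazolidin-2-one; 7 3-methylbut-2-enoyl chloride
Product: 8 (4R)-4-benzyl-3-(3-methylbut-2-enoyl)-1,3-oxazolidin-2-one
Conditions: n-BuLi, THF, −78 °C; then 7, −78 → 0 °C
Reagents that add atoms: none
Why: N-acylation of the lithiated oxazolidinone with an acid chloride is the standard entry to N-enoyl imides.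

Step 5
Reactants: 8 (4R)-4-benzyl-3-(3-methylbut-2-enoyl)-1,3-oxazolidin-2-one; 5 (2Z)-1-bromo-4-(tert-butyldimethylsilyloxy)-2-methylbut-2-ene
Product: 9 (4R)-4-benzyl-3-[(2R,4Z)-6-(tert-butyldimethylsilyloxy)-4-methyl-2-(prop-1-en-2-yl)hex-4-enoyl]-1,3-oxazolidin-2-one
Conditions: NaN(SiMe3)2, THF, −78 °C; then 5, −78 → −40 °C
Reagents that add atoms: none
Why: Deconjugative Evans alkylation (the lavandulol-type α-alkylation): γ-deprotonation gives the chelated (Z)-dienolate, which is alkylated at the α-carbon on the face opposite the benzyl group, setting C1 of the target as 2R in 9 and forming C1–C6.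

Step 6
Reactants: 9 (4R)-4-benzyl-3-[(2R,4Z)-6-(tert-butyldimethylsilyloxy)-4-methyl-2-(prop-1-en-2-yl)hex-4-enoyl]-1,3-oxazolidin-2-one
Product: 10 (2R,4Z)-6-(tert-butyldimethylsilyloxy)-4-methyl-2-(prop-1-en-2-yl)hex-4-en-1-ol
Conditions: LiBH4, MeOH (1 equiv), Et2O, 0 °C
Reagents that add atoms: none
Why: Reductive cleavage of the imide by the borohydride should release the primary alcohol and the auxiliary under non-epimerising conditions.

Step 7
Reactants: 10 (2R,4Z)-6-(tert-butyldimethylsilyloxy)-4-methyl-2-(prop-1-en-2-yl)hex-4-en-1-ol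
Product: 11 (2R,4Z)-6-(tert-butyldimethylsilyloxy)-4-methyl-2-(prop-1-en-2-yl)hex-4-enal
Conditions: Dess–Martin periodinane, NaHCO3, CH2Cl2, 0 °C; crude aldehyde used at once
Reagents that add atoms: none
Why: Buffered Dess–Martin oxidation is non-basic, so the α-isopropenyl aldehyde should form without epimerisation or migration of the alkene into conjugation.

Step 8
Reactants: 11 (2R,4Z)-6-(tert-butyldimethylsilyloxy)-4-methyl-2-(prop-1-en-2-yl)hex-4-enal
Product: 12 tert-butyl{[(2Z,5S,6Z)-7-iodo-3-methyl-5-(prop-1-en-2-yl)octa-2,6-dien-1-yl]oxy}dimethylsilane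
Conditions: EtPPh3I, n-BuLi, THF, 0 °C; I2, −78 °C; NaN(SiMe3)2, −20 °C; then 11, −78 °C
Reagents that add atoms: ethyltriphenylphosphonium iodide, CC[P+](c1ccccc1)(c1ccccc1)c1ccccc1.[I-]; iodine, II
Why: Stork–Zhao-type Wittig olefination with the α-iodoethylidene ylide should give, under kinetic control at −78 °C, the (Z)-2-iodoalkene with iodine cis to the C1 chain, forming C2=C3.

Step 9
Reactants: 12 tert-butyl{[(2Z,5S,6Z)-7-iodo-3-methyl-5-(prop-1-en-2-yl)octa-2,6-dien-1-yl]oxy}dimethylsilane
Product: 13 ethyl (3Z,5S,7Z)-9-(tert-butyldimethylsilyloxy)-3,7-dimethyl-5-(prop-1-en-2-yl)nona-3,7-dienoate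
Conditions: BrZnCH2CO2Et (from BrCH2CO2Et, Zn, cat. Me3SiCl, THF), Pd2(dba)3 (2.5 mol %), XPhos (10 mol %), THF, 50 °C
Reagents that add atoms: ethyl bromozincacetate (from ethyl bromoacetate and zinc), CCOC(=O)C[Zn]Br
Why: Negishi-type cross-coupling of the Reformatsky reagent with the alkenyl iodide (oxidative addition to zerovalent palladium, transmetallation, reductive elimination) proceeds with retention of alkene geometry and forms C3–C4, giving the β,γ-unsaturated ester directly.

Step 10
Reactants: 13 ethyl (3Z,5S,7Z)-9-(tert-butyldimethylsilyloxy)-3,7-dimethyl-5-(prop-1-en-2-yl)nona-3,7-dienoate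
Product: 15 (3Z,5S,7Z)-9-hydroxy-3,7-dimethyl-5-(prop-1-en-2-yl)nona-3,7-dienoic acid, via hydroxy ester 14 (not isolated)
Conditions: Bu4NF, THF, 0 °C → rt; then LiOH, H2O–MeOH, 0 °C → rt; 1 M HCl to pH 4
Reagents that add atoms: lithium hydroxide, [Li+].[OH-]
Why: Fluoride desilylation followed in the same flask by mild saponification of the unhindered ethyl ester should give the seco acid, the carboxylate being resistant to migration of the Z alkene into conjugation.

Step 11
Reactants: 15 (3Z,5S,7Z)-9-hydroxy-3,7-dimethyl-5-(prop-1-en-2-yl)nona-3,7-dienoic acid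
Product: 16 (4Z,6S,8Z)-4,8-dimethyl-6-(prop-1-en-2-yl)-3,6,7,10-tetrahydro-2H-oxecin-2-one
Conditions: PPh3, DIAD, toluene–THF, slow addition of 15 (final 2 mM), 0 °C → rt
Reagents that add atoms: none
Why: Mitsunobu macrolactonisation, in which the internal carboxylate displaces the alkoxyphosphonium ion of the primary allylic alcohol at C11 under high dilution, avoids acyl activation of the β,γ-unsaturated acid (no ketene formation or conjugation), and the two Z alkenes hold the chain ends close.

Step 12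
Reactants: 16 (4Z,6S,8Z)-4,8-dimethyl-6-(prop-1-en-2-yl)-3,6,7,10-tetrahydro-2H-oxecin-2-one
Product: 19 (1S,4S,6S)-6-ethenyl-2,6-dimethyl-4-(prop-1-en-2-yl)cyclohex-2-ene-1-carboxylic acid, via silyl ketene acetal 17 (not isolated), via trimethylsilyl ester 18 (not isolated)
Conditions: KN(SiMe3)2, Me3SiCl–Et3N, THF, −78 °C → rt, then 60 °C; 1 M HCl
Reagents that add atoms: none
Why: Deprotonation at C4 (α to the lactone carbonyl and allylic to C2=C3) with internal Me3SiCl trapping gives the ring-constrained silyl ketene acetal 17, whose six-centre array C4=C7(OSi)–O–C11–C10=C5 undergoes a concerted suprafacial [3,3] shift that forms C4–C5, breaks O–C11 and turns C10=C11 into the vinyl group, the silyl ester 18 being hydrolysed on work-up. The closest known reaction type is the Ireland–Claisen ring contraction of macrocyclic allylic lactones to cis-2-alkenylcycloalkanecarboxylic acids. The cyclohexene ring closes transannularly: the four-atom bridge C3=C2–C1–C6 already joins the two termini, so the new σ-bond converts the ten-membered lactone into the six-membered carbocycle with the pericyclic array cis-fused to the forming ring (boat-like for the ring-cis ketene acetal drawn, chair-like for the other ketene acetal geometry). C4 and C5 are therefore set together by the ring constraint, because so short a bridge can only span syn-oriented termini, which places the carboxyl carbon C7 and the vinyl group cis and the C5 methyl trans to them whichever ketene acetal reacts. The sense of both centres relative to C1 is controlled by the existing stereocentre: in the forming half-chair the isopropenyl group should sit pseudoequatorial (avoiding a 1,3-syn clash with the axial C5 methyl) while A(1,2) strain with the C3 methyl holds C7 pseudoaxial, which puts isopropenyl, C7 and vinyl on one face. The step needs this facial selectivity and a Z C2=C3 alkene (an E alkene cannot span a cyclohexene); the latter is secured by the stereodefined alkenyl iodide coupling, and silylation at −78 °C should outrun fragmentation of the enolate to a ketene.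

Step 13
Reactants: 19 (1S,4S,6S)-6-ethenyl-2,6-dimethyl-4-(prop-1-en-2-yl)cyclohex-2-ene-1-carboxylic acid
Product: 20 [(1S,4S,6S)-6-ethenyl-2,6-dimethyl-4-(prop-1-en-2-yl)cyclohex-2-en-1-yl]methanol
Conditions: LiAlH4, THF, 0 °C → reflux
Reagents that add atoms: none
Why: Hydride reduction of the hindered carboxylic acid should give the primary alcohol C7–OH without touching the isolated alkenes or the C4 configuration.

Step 14
Reactants: 20 [(1S,4S,6S)-6-ethenyl-2,6-dimethyl-4-(prop-1-en-2-yl)cyclohex-2-en-1-yl]methanol; 21 umbelliferone (7-hydroxy-2H-chromen-2-one)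
Product: 22 7-{[(1S,4S,6S)-6-ethenyl-2,6-dimethyl-4-(prop-1-en-2-yl)cyclohex-2-en-1-yl]methoxy}-2H-chromen-2-one
Conditions: PPh3, DIAD, THF, 0 → 50 °C
Reagents that add atoms: none
Why: Mitsunobu etherification, in which the acidic 7-hydroxyl of the coumarin (pKa about 8) displaces the alkoxyphosphonium ion at the primary C7 carbon, touches no stereocentre.

Step 15
Reactants: 22 7-{[(1S,4S,6S)-6-ethenyl-2,6-dimethyl-4-(prop-1-en-2-yl)cyclohex-2-en-1-yl]methoxy}-2H-chromen-2-one
Product: 23 3-[(1R,2R,5S)-1,3-dimethyl-2-{[(2-oxo-2H-chromen-7-yl)oxy]methyl}-5-(prop-1-en-2-yl)cyclohex-3-en-1-yl]propanal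
Conditions: Rh(acac)(CO)2 (1 mol %), BiPhePhos (2 mol %), CO/H2 (1:1, 5 bar), toluene, 60 °C
Reagents that add atoms: carbon monoxide, [C-]#[O+]
Why: Linear-selective hydroformylation with the rhodium/bulky bisphosphite catalyst strongly prefers a monosubstituted alkene over 1,1-disubstituted, trisubstituted and conjugated ones, and the vinyl group on quaternary C5 has no allylic hydrogen and cannot take the formyl group at C10, so only the C12 aldehyde should form.

Step 16
Reactants: 23 3-[(1R,2R,5S)-1,3-dimethyl-2-{[(2-oxo-2H-chromen-7-yl)oxy]methyl}-5-(prop-1-en-2-yl)cyclohex-3-en-1-yl]propanal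
Product: 24 3-[(1R,2R,5S)-1,3-dimethyl-2-{[(2-oxo-2H-chromen-7-yl)oxy]methyl}-5-(prop-1-en-2-yl)cyclohex-3-en-1-yl]propanoic acid
Conditions: NaClO2, NaH2PO4, 2-methylbut-2-ene, t-BuOH–H2O, 0 °C → rt
Reagents that add atoms: sodium chlorite, [Na+].[O-]Cl=O
Why: Pinnick oxidation, with the hypochlorous acid scavenged by 2-methylbut-2-ene, should convert the aldehyde into the acid without affecting the alkenes or the coumarin.

**Compound list**

1 | 2-(tert-butyldimethylsilyloxy)acetaldehyde | O=CCO[Si](C)(C)C(C)(C)C | starting material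
2 | ethyl 2-[bis(2,2,2-trifluoroethoxy)phosphoryl]propanoate | CCOC(=O)C(C)P(=O)(OCC(F)(F)F)OCC(F)(F)F | starting material
3 | ethyl (2Z)-4-(tert-butyldimethylsilyloxy)-2-methylbut-2-enoate | CCOC(=O)/C(C)=C\CO[Si](C)(C)C(C)(C)C | intermediate
4 | (2Z)-4-(tert-butyldimethylsilyloxy)-2-methylbut-2-en-1-ol | OC/C(C)=C\CO[Si](C)(C)C(C)(C)C | intermediate
5 | (2Z)-1-bromo-4-(tert-butyldimethylsilyloxy)-2-methylbut-2-ene | BrC/C(C)=C\CO[Si](C)(C)C(C)(C)C | intermediate
6 | (4R)-4-benzyl-1,3-oxazolidin-2-one | O=C1N[C@H](Cc2ccccc2)CO1 | starting material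
7 | 3-methylbut-2-enoyl chloride | CC(C)=CC(=O)Cl | starting material
8 | (4R)-4-benzyl-3-(3-methylbut-2-enoyl)-1,3-oxazolidin-2-one | CC(C)=CC(=O)N1[C@H](Cc2ccccc2)COC1=O | intermediate
9 | (4R)-4-benzyl-3-[(2R,4Z)-6-(tert-butyldimethylsilyloxy)-4-methyl-2-(prop-1-en-2-yl)hex-4-enoyl]-1,3-oxazolidin-2-one | C=C(C)[C@@H](C/C(C)=C\CO[Si](C)(C)C(C)(C)C)C(=O)N1[C@H](Cc2ccccc2)COC1=O | intermediate
10 | (2R,4Z)-6-(tert-butyldimethylsilyloxy)-4-methyl-2-(prop-1-en-2-yl)hex-4-en-1-ol | C=C(C)[C@@H](C/C(C)=C\CO[Si](C)(C)C(C)(C)C)CO | intermediate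
11 | (2R,4Z)-6-(tert-butyldimethylsilyloxy)-4-methyl-2-(prop-1-en-2-yl)hex-4-enal | C=C(C)[C@@H](C/C(C)=C\CO[Si](C)(C)C(C)(C)C)C=O | intermediate
12 | tert-butyl{[(2Z,5S,6Z)-7-iodo-3-methyl-5-(prop-1-en-2-yl)octa-2,6-dien-1-yl]oxy}dimethylsilane | C=C(C)[C@@H](C/C(C)=C\CO[Si](C)(C)C(C)(C)C)/C=C(/C)I | intermediate
13 | ethyl (3Z,5S,7Z)-9-(tert-butyldimethylsilyloxy)-3,7-dimethyl-5-(prop-1-en-2-yl)nona-3,7-dienoate | C=C(C)[C@@H](C/C(C)=C\CO[Si](C)(C)C(C)(C)C)/C=C(/C)CC(=O)OCC | intermediate
14 | ethyl (3Z,5S,7Z)-9-hydroxy-3,7-dimethyl-5-(prop-1-en-2-yl)nona-3,7-dienoate (not isolated) | C=C(C)[C@@H](C/C(C)=C\CO)/C=C(/C)CC(=O)OCC | intermediate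
15 | (3Z,5S,7Z)-9-hydroxy-3,7-dimethyl-5-(prop-1-en-2-yl)nona-3,7-dienoic acid | C=C(C)[C@@H](C/C(C)=C\CO)/C=C(/C)CC(=O)O | intermediate
16 | (4Z,6S,8Z)-4,8-dimethyl-6-(prop-1-en-2-yl)-3,6,7,10-tetrahydro-2H-oxecin-2-one | O=C1C/C(C)=C\[C@@H](C(C)=C)C/C(C)=C\CO1 | intermediate
17 | trimethyl{[(2E,4Z,6S,8Z)-4,8-dimethyl-6-(prop-1-en-2-yl)-6,7-dihydro-10H-oxecin-2-yl]oxy}silane (not isolated) | C[Si](C)(C)O/C1=C/C(C)=C\[C@@H](C(C)=C)C/C(C)=C\CO1 | intermediate
18 | trimethylsilyl (1S,4S,6S)-6-ethenyl-2,6-dimethyl-4-(prop-1-en-2-yl)cyclohex-2-ene-1-carboxylate (not isolated) | C=C(C)[C@@H]1C=C(C)[C@H](C(=O)O[Si](C)(C)C)[C@](C)(C=C)C1 | intermediate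
19 | (1S,4S,6S)-6-ethenyl-2,6-dimethyl-4-(prop-1-en-2-yl)cyclohex-2-ene-1-carboxylic acid | C=C(C)[C@@H]1C=C(C)[C@H](C(=O)O)[C@](C)(C=C)C1 | intermediate
20 | [(1S,4S,6S)-6-ethenyl-2,6-dimethyl-4-(prop-1-en-2-yl)cyclohex-2-en-1-yl]methanol | C=C(C)[C@@H]1C=C(C)[C@H](CO)[C@](C)(C=C)C1 | intermediate
21 | umbelliferone (7-hydroxy-2H-chromen-2-one) | O=c1ccc2ccc(O)cc2o1 | starting material
22 | 7-{[(1S,4S,6S)-6-ethenyl-2,6-dimethyl-4-(prop-1-en-2-yl)cyclohex-2-en-1-yl]methoxy}-2H-chromen-2-one | C=C(C)[C@@H]1C=C(C)[C@H](COc2ccc3ccc(=O)oc3c2)[C@](C)(C=C)C1 | intermediate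
23 | 3-[(1R,2R,5S)-1,3-dimethyl-2-{[(2-oxo-2H-chromen-7-yl)oxy]methyl}-5-(prop-1-en-2-yl)cyclohex-3-en-1-yl]propanal | C=C(C)[C@@H]1C=C(C)[C@H](COc2ccc3ccc(=O)oc3c2)[C@](C)(CCC=O)C1 | intermediate
24 | 3-[(1R,2R,5S)-1,3-dimethyl-2-{[(2-oxo-2H-chromen-7-yl)oxy]methyl}-5-(prop-1-en-2-yl)cyclohex-3-en-1-yl]propanoic acid (CNP0301632.1) | C=C(C)[C@@H]1C=C(C)[C@H](COc2ccc3ccc(=O)oc3c2)[C@](C)(CCC(=O)O)C1 | target

**Step count**

Total: 16 steps. Longest linear sequence: 15 steps (1 → 24 through steps 1–3 and 5–16; step 4 is a one-step branch).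

**Steps most likely to fail**

Step 12 (ring contraction). What may go wrong is poor facial discrimination with respect to the C1 centre, the pathway with a pseudoaxial isopropenyl group competing in the strained transannular array, or fragmentation of the potassium enolate before silylation. The fallback sets out from lactone 16 and comes back at acid 19; it moves the control from the ring conformation to a chiral boron reagent and replaces the basic enolisation by a soft one. Lactone 16 would be treated with trans-2-bromo-1,3-bis(4-methylbenzenesulfonyl)-4,5-diphenyl-1,3,2-diazaborolidine (whichever enantiomer reinforces the substrate bias) and i-Pr2NEt in CH2Cl2 at −78 °C. This should give the boron ketene acetal trans-2-{[(2Z,4Z,6S,8Z)-4,8-dimethyl-6-(prop-1-en-2-yl)-6,7-dihydro-10H-oxecin-2-yl]oxy}-1,3-bis(4-methylbenzenesulfonyl)-4,5-diphenyl-1,3,2-diazaborolidine F1. On warming, F1 undergoes the same transannular [3,3] shift under reagent control to the acyloxyborane trans-1,3-bis(4-methylbenzenesulfonyl)-4,5-diphenyl-1,3,2-diazaborolidin-2-yl (1S,4S,6S)-6-ethenyl-2,6-dimethyl-4-(prop-1-en-2-yl)cyclohex-2-ene-1-carboxylate F2, and aqueous work-up returns 19 together with the recoverable bis-sulfonamide. Enantioselective boron-enolate Claisen rearrangement, including its use for macrolactone ring contraction, is known chemistry.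

Step 11 (macrolactonisation). Intermolecular esterification to the diolide and oligomers may outrun closure of the strained ten-membered ring, or the allylic alkoxyphosphonium ion may collapse by SN2′ attack or elimination. The fallback sets out from hydroxy acid 15 and comes back at lactone 16; it changes the ring-closing event from alkyl–oxygen to acyl–oxygen bond formation under neutral double activation (Corey–Nicolaou lactonisation, Gerlach variant). Acid 15 with 2,2′-dipyridyl disulfide and PPh3 would give S-pyridin-2-yl (3Z,5S,7Z)-9-hydroxy-3,7-dimethyl-5-(prop-1-en-2-yl)nona-3,7-dienethioate F3, which is added slowly to AgOSO2CF3 in toluene at room temperature (or to refluxing toluene) so that the hydroxyl is acylated within the bound complex to give 16.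

Step 8 (α-iodo-Wittig olefination, together with the coupling of step 9). The basic ylide may epimerise the α-isopropenyl aldehyde or move its alkene into conjugation, and the Z selectivity may erode. The fallback sets out from aldehyde 11 and comes back at ester 13; it replaces the iodoalkene/zinc enolate pair by a less basic Z-selective olefination and an Arndt–Eistert homologation. Still–Gennari olefination of 11 with phosphonate 2 (KN(SiMe3)2, 18-crown-6, −78 °C) would give ethyl (2Z,4S,6Z)-8-(tert-butyldimethylsilyloxy)-2,6-dimethyl-4-(prop-1-en-2-yl)octa-2,6-dienoate F4. Saponification with LiOH gives (2Z,4S,6Z)-8-(tert-butyldimethylsilyloxy)-2,6-dimethyl-4-(prop-1-en-2-yl)octa-2,6-dienoic acid F5. Activation with isobutyl chloroformate and Et3N gives the mixed anhydride (2Z,4S,6Z)-8-(tert-butyldimethylsilyloxy)-2,6-dimethyl-4-(prop-1-en-2-yl)octa-2,6-dienoic isobutyl carbonic anhydride F6, and diazomethane converts it into (3Z,5S,7Z)-9-(tert-butyldimethylsilyloxy)-1-diazo-3,7-dimethyl-5-(prop-1-en-2-yl)nona-3,7-dien-2-one F7. Photochemical Wolff rearrangement of F7 in ethanol, in which the alkenyl group migrates with retention of geometry, would give 13.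

**Further compounds**

F1 | step 12 | trans-2-{[(2Z,4Z,6S,8Z)-4,8-dimethyl-6-(prop-1-en-2-yl)-6,7-dihydro-10H-oxecin-2-yl]oxy}-1,3-bis(4-methylbenzenesulfonyl)-4,5-diphenyl-1,3,2-diazaborolidine (hand of the boron reagent not drawn here or in F2) | Cc1ccc(cc1)S(=O)(=O)N1B(O/C2=C/C(C)=C\[C@@H](C(C)=C)C/C(C)=C\CO2)N(S(=O)(=O)c2ccc(C)cc2)C(c2ccccc2)C1c1ccccc1
F2 | step 12 | trans-1,3-bis(4-methylbenzenesulfonyl)-4,5-diphenyl-1,3,2-diazaborolidin-2-yl (1S,4S,6S)-6-ethenyl-2,6-dimethyl-4-(prop-1-en-2-yl)cyclohex-2-ene-1-carboxylate | C=C(C)[C@@H]1C=C(C)[C@H](C(=O)OB2N(S(=O)(=O)c3ccc(C)cc3)C(c3ccccc3)C(c3ccccc3)N2S(=O)(=O)c2ccc(C)cc2)[C@](C)(C=C)C1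
F3 | step 11 | S-pyridin-2-yl (3Z,5S,7Z)-9-hydroxy-3,7-dimethyl-5-(prop-1-en-2-yl)nona-3,7-dienethioate | C=C(C)[C@@H](C/C(C)=C\CO)/C=C(/C)CC(=O)Sc1ccccn1
F4 | step 8 | ethyl (2Z,4S,6Z)-8-(tert-butyldimethylsilyloxy)-2,6-dimethyl-4-(prop-1-en-2-yl)octa-2,6-dienoate | C=C(C)[C@@H](C/C(C)=C\CO[Si](C)(C)C(C)(C)C)/C=C(/C)C(=O)OCC
F5 | step 8 | (2Z,4S,6Z)-8-(tert-butyldimethylsilyloxy)-2,6-dimethyl-4-(prop-1-en-2-yl)octa-2,6-dienoic acid | C=C(C)[C@@H](C/C(C)=C\CO[Si](C)(C)C(C)(C)C)/C=C(/C)C(=O)O
F6 | step 8 | (2Z,4S,6Z)-8-(tert-butyldimethylsilyloxy)-2,6-dimethyl-4-(prop-1-en-2-yl)octa-2,6-dienoic isobutyl carbonic anhydride | C=C(C)[C@@H](C/C(C)=C\CO[Si](C)(C)C(C)(C)C)/C=C(/C)C(=O)OC(=O)OCC(C)C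
F7 | step 8 | (3Z,5S,7Z)-9-(tert-butyldimethylsilyloxy)-1-diazo-3,7-dimethyl-5-(prop-1-en-2-yl)nona-3,7-dien-2-one | C=C(C)[C@@H](C/C(C)=C\CO[Si](C)(C)C(C)(C)C)/C=C(/C)C(=O)C=[N+]=[N-]
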